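**Plan**
- Retrosynthesis: with the late protecting-group steps set aside, ring B is cut at B1–B6 (aldol), the open chain at C6–C7 and C4–C5 (two acylations of acetoacetate-derived anions), and ring A at its O–CH2 ether bond and its carboxyl C–C bond, back to olivetol.
- Enabling feature: ring B (B1 CO2H, B2 OH, B3 H, B4 OMe, B5 O-aryl, B6 pentyl) is an olivetolate. B1–B6 map onto C2–C7 of a 3,5,7-trioxododecanoate, and only the ether oxygen on chain C6 is foreign to the polyketide.
- Forward: ring A comes from olivetol (carboxylation, tert-butyl ester, 4-O-benzyl ether); its remaining phenol is O-alkylated with methyl bromoacetate, so the diaryl ether oxygen is in place before ring B exists.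
- Chain: the benzyl acetoacetate dianion is acylated by that ester (C4–C5), then the derived trianion by a hexanoyl Weinreb amide (C6–C7). Ring B closes by C2-to-C7 aldol condensation and aromatises.
- End game: tert-butyl ester cleavage, one-pot methylation of the ring A acid and the B4 hydroxyl, hydrogenolysis of both benzyl groups.
- Stereochemistry: the target has no stereocentre, so nothing has to be set.

Key step: step 8

Remark: triketo ester 11 is a mixture of keto–enol tautomers and is drawn as its chelated C6–C7 enol; C6 of the keto form and the three sp3 centres of the transient adduct 12 are configurationally irrelevant and are left undefined.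

**Step 1**
Reactants: 1 olivetol (5-pentylbenzene-1,3-diol)
Product: 2 olivetolic acid (2,4-dihydroxy-6-pentylbenzoic acid)
Conditions: MeOMgOCO2Me (2 M in DMF, 4 equiv), 120 °C; then cold 2 M HCl
Reagents that add atoms: methylmagnesium carbonate, COC(=O)O[Mg]OC
Why: Kolbe–Schmitt-type carboxylation in which the reagent delivers CO2 ortho to a phenol and holds the product as a magnesium salicylate chelate, which should favour the 2,4-dihydroxy-6-pentyl acid and protect it from decarboxylation until acidification.

**Step 2**
Reactants: 2 olivetolic acid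
Product: 3 tert-butyl 2,4-dihydroxy-6-pentylbenzoate
Conditions: t-BuOC(=NH)CCl3 (2 equiv), CH2Cl2/THF, rt
Reagents that add atoms: tert-butyl 2,2,2-trichloroacetimidate, CC(C)(C)OC(=N)C(Cl)(Cl)Cl
Why: imidate esterification, in which the carboxylic acid itself protonates the trichloroacetimidate and is tert-butylated, while the phenols are not acidic enough to react without a Lewis acid.

**Step 3**
Reactants: 3 tert-butyl 2,4-dihydroxy-6-pentylbenzoate
Product: 4 tert-butyl 4-(benzyloxy)-2-hydroxy-6-pentylbenzoate
Conditions: BnBr (1.05 equiv), K2CO3, acetone, rt → 40 °C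
Reagents that add atoms: benzyl bromide, BrCc1ccccc1
Why: Williamson etherification that should be selective for the 4-hydroxyl, because the 2-hydroxyl is tied up in a hydrogen bond to the ester carbonyl and is less acidic and less nucleophilic.

**Step 4**
Reactants: 4 tert-butyl 4-(benzyloxy)-2-hydroxy-6-pentylbenzoate; 5 methyl bromoacetate
Product: 6 tert-butyl 4-(benzyloxy)-2-(2-methoxy-2-oxoethoxy)-6-pentylbenzoate
Conditions: K2CO3, DMF, 60 °C
Reagents that add atoms: none
Why: Williamson etherification of the chelated phenol by a reactive α-halo ester in a dipolar aprotic solvent; carbonate is too weak to start a Dieckmann closure onto the hindered tert-butyl ester.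

**Step 5**
Reactants: 6 tert-butyl 4-(benzyloxy)-2-(2-methoxy-2-oxoethoxy)-6-pentylbenzoate; 7 benzyl acetoacetate
Product: 8 benzyl 6-[5-(benzyloxy)-2-(tert-butoxycarbonyl)-3-pentylphenoxy]-3,5-dioxohexanoate
Conditions: 7 (2.2 equiv), LiN(i-Pr)2 (4.4 equiv), THF, −78 → 0 °C; then 6, −78 → −20 °C; cold 1 M HCl
Reagents that add atoms: none
Why: Claisen condensation of the acetoacetate dianion through its terminal carbon with the activated α-aryloxy methyl ester; the excess dianion absorbs the acidic proton of the product, and the di-ortho-substituted tert-butyl benzoate is too hindered to be attacked.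

**Step 6**
Reactants: 9 hexanoyl chloride
Product: 10 N-methoxy-N-methylhexanamide
Conditions: MeNHOMe·HCl, K2CO3, CH2Cl2/H2O, 0 °C → rt
Reagents that add atoms: N,O-dimethylhydroxylamine hydrochloride, CNOC.Cl
Why: Schotten–Baumann N-acylation of the hydroxylamine by the acid chloride gives the Weinreb amide.

**Step 7**
Reactants: 8 benzyl 6-[5-(benzyloxy)-2-(tert-butoxycarbonyl)-3-pentylphenoxy]-3,5-dioxohexanoate; 10 N-methoxy-N-methylhexanamide
Product: 11 benzyl 6-[5-(benzyloxy)-2-(tert-butoxycarbonyl)-3-pentylphenoxy]-3,5,7-trioxododecanoate (chelated C6–C7 enol drawn)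
Conditions: LiN(i-Pr)2 (3.3 equiv), THF, −78 → −20 °C; then 10 (1.2 equiv), −78 → 0 °C; cold 1 M HCl
Reagents that add atoms: none
Why: terminal acylation of a 3,5-dioxo ester trianion (Claisen-type Weinreb ketone synthesis), in which the last-formed, least stabilised carbanion at C6, acidified by the aryloxy group, attacks the amide; the lithium-chelated tetrahedral intermediate persists until the quench, so neither over-addition nor proton exchange with the product occurs, and the tert-butyl ester of ring A resists closure to a benzofuranone at low temperature.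

**Step 8**
Reactants: 11 benzyl 6-[5-(benzyloxy)-2-(tert-butoxycarbonyl)-3-pentylphenoxy]-3,5,7-trioxododecanoate
Product: 13 benzyl 5-[5-(benzyloxy)-2-(tert-butoxycarbonyl)-3-pentylphenoxy]-2,4-dihydroxy-6-pentylbenzoate, via cyclic aldol adduct 12 (not isolated)
Conditions: Et3N (3 equiv), CH2Cl2, 0 °C → rt; then 1 M HCl, THF, rt
Reagents that add atoms: none
Why: Triethylamine generates the enolate of the triketo ester, and the C2 carbon, flanked by the benzyl ester and the C3 ketone, adds to the C7 ketone, which the inductive pull of the C6 aryloxy group makes the most electrophilic carbonyl; the cyclohexanedione adduct 12 loses water on acidification and the C3 and C5 carbonyls enolise to the resorcinol hydroxyls at B2 and B4. The closest known reaction is the biomimetic aldol cyclisation–aromatisation of 3,5,7-triketo esters to 2,4-dihydroxybenzoates. Ring B closes in a 6-exo-trig mode, allowed for the C2 enolate both in its enolendo form (C2=C3) and through the ester enolate (enolexo). No stereocentre is created in the product, and the three centres of 12 are erased on aromatisation. The step needs folding selectivity: Claisen closure of C6 onto the ester carbon would create a quaternary aryloxy carbon that cannot aromatise and needs alkoxide-strength base, lactonisation to a 4-hydroxy-2-pyrone needs heat or a strong amidine base, and the ring A tert-butyl ester between two ortho substituents is not attacked, so with a mild amine base at room temperature only the aldol path has an irreversible, aromatising exit.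

**Step 9**
Reactants: 13 benzyl 5-[5-(benzyloxy)-2-(tert-butoxycarbonyl)-3-pentylphenoxy]-2,4-dihydroxy-6-pentylbenzoate
Product: 14 benzyl 5-[5-(benzyloxy)-2-carboxy-3-pentylphenoxy]-2,4-dihydroxy-6-pentylbenzoate
Conditions: CF3CO2H/CH2Cl2 (1:4), 0 °C → rt
Reagents that add atoms: none
Why: acidolysis of the tert-butyl ester by alkyl–oxygen cleavage with loss of isobutene; the benzyl ester and the benzyl aryl ether should survive brief exposure at low temperature, and no dehydrating agent is present that could lactonise the acid onto the B4 hydroxyl.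

**Step 10**
Reactants: 14 benzyl 5-[5-(benzyloxy)-2-carboxy-3-pentylphenoxy]-2,4-dihydroxy-6-pentylbenzoate
Product: 15 benzyl 5-[5-(benzyloxy)-2-(methoxycarbonyl)-3-pentylphenoxy]-2-hydroxy-4-methoxy-6-pentylbenzoate
Conditions: MeI (2.2 equiv), K2CO3, acetone, rt
Reagents that add atoms: iodomethane, CI
Why: O-alkylation of the carboxylate and of the free B4 phenoxide (Williamson-type); the B2 hydroxyl is locked in a hydrogen bond to the benzyl ester carbonyl and should stay unmethylated with two equivalents of iodomethane.

**Step 11**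
Reactants: 15 benzyl 5-[5-(benzyloxy)-2-(methoxycarbonyl)-3-pentylphenoxy]-2-hydroxy-4-methoxy-6-pentylbenzoate
Product: 16 epiphorellic acid 1 (2-hydroxy-5-[5-hydroxy-2-(methoxycarbonyl)-3-pentylphenoxy]-4-methoxy-6-pentylbenzoic acid)
Conditions: H2 (1 atm), Pd/C (10% palladium on carbon), EtOAc, rt
Reagents that add atoms: none
Why: catalytic hydrogenolysis cleaves the benzylic C–O bonds of the benzyl ester and the benzyl ether in one operation and leaves the diaryl ether, the methyl ester and the methyl ether untouched.

**Compound list**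
1 | olivetol (5-pentylbenzene-1,3-diol) | CCCCCc1cc(O)cc(O)c1 | starting material
2 | olivetolic acid (2,4-dihydroxy-6-pentylbenzoic acid) | CCCCCc1cc(O)cc(O)c1C(=O)O | intermediate
3 | tert-butyl 2,4-dihydroxy-6-pentylbenzoate | CCCCCc1cc(O)cc(O)c1C(=O)OC(C)(C)C | intermediate
4 | tert-butyl 4-(benzyloxy)-2-hydroxy-6-pentylbenzoate | CCCCCc1cc(OCc2ccccc2)cc(O)c1C(=O)OC(C)(C)C | intermediate
5 | methyl bromoacetate | COC(=O)CBr | starting material
6 | tert-butyl 4-(benzyloxy)-2-(2-methoxy-2-oxoethoxy)-6-pentylbenzoate | CCCCCc1cc(OCc2ccccc2)cc(OCC(=O)OC)c1C(=O)OC(C)(C)C | intermediate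
7 | benzyl acetoacetate | CC(=O)CC(=O)OCc1ccccc1 | starting material
8 | benzyl 6-[5-(benzyloxy)-2-(tert-butoxycarbonyl)-3-pentylphenoxy]-3,5-dioxohexanoate | CCCCCc1cc(OCc2ccccc2)cc(OCC(=O)CC(=O)CC(=O)OCc2ccccc2)c1C(=O)OC(C)(C)C | intermediate
9 | hexanoyl chloride | CCCCCC(=O)Cl | starting material
10 | N-methoxy-N-methylhexanamide | CCCCCC(=O)N(C)OC | intermediate
11 | benzyl 6-[5-(benzyloxy)-2-(tert-butoxycarbonyl)-3-pentylphenoxy]-3,5,7-trioxododecanoate, drawn as the chelated (6E) C6–C7 enol | O=C(OCc1ccccc1)CC(=O)CC(=O)/C(Oc1cc(OCc2ccccc2)cc(CCCCC)c1C(=O)OC(C)(C)C)=C(\O)CCCCC | intermediate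
12 | benzyl 3-[5-(benzyloxy)-2-(tert-butoxycarbonyl)-3-pentylphenoxy]-2-hydroxy-4,6-dioxo-2-pentylcyclohexane-1-carboxylate (cyclic aldol adduct, transient mixture of diastereomers and enol tautomers, configuration undefined) | CCCCCC1(O)C(Oc2cc(OCc3ccccc3)cc(CCCCC)c2C(=O)OC(C)(C)C)C(=O)CC(=O)C1C(=O)OCc1ccccc1 | intermediate (not isolated)
13 | benzyl 5-[5-(benzyloxy)-2-(tert-butoxycarbonyl)-3-pentylphenoxy]-2,4-dihydroxy-6-pentylbenzoate | CCCCCc1cc(OCc2ccccc2)cc(Oc2c(O)cc(O)c(C(=O)OCc3ccccc3)c2CCCCC)c1C(=O)OC(C)(C)C | intermediate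
14 | benzyl 5-[5-(benzyloxy)-2-carboxy-3-pentylphenoxy]-2,4-dihydroxy-6-pentylbenzoate | CCCCCc1cc(OCc2ccccc2)cc(Oc2c(O)cc(O)c(C(=O)OCc3ccccc3)c2CCCCC)c1C(=O)O | intermediate
15 | benzyl 5-[5-(benzyloxy)-2-(methoxycarbonyl)-3-pentylphenoxy]-2-hydroxy-4-methoxy-6-pentylbenzoate | CCCCCc1cc(OCc2ccccc2)cc(Oc2c(OC)cc(O)c(C(=O)OCc3ccccc3)c2CCCCC)c1C(=O)OC | intermediate
16 | epiphorellic acid 1 (2-hydroxy-5-[5-hydroxy-2-(methoxycarbonyl)-3-pentylphenoxy]-4-methoxy-6-pentylbenzoic acid) | CCCCCc1cc(O)cc(Oc2c(OC)cc(O)c(C(=O)O)c2CCCCC)c1C(=O)OC | target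

**Totals**
Total step count: 11. Longest linear sequence: 10 steps (steps 1–5 and 7–11, from olivetol); step 6 is a one-step side branch.

**Steps most likely to fail**

Step 7. Acyl transfer from the amide to the crowded, aryloxy-bearing C6 carbanion may be sluggish. That would leave time for proton exchange with the α-CH2 of the amide, for closure of the C6 carbanion onto the ring A ester, or for O-acylation. The fallback changes the electrophile and the oxidation level. It sets out from 8: the trianion, generated as before, is trapped at −78 °C with hexanal, a fast and irreversible aldol addition, to give benzyl 6-[5-(benzyloxy)-2-(tert-butoxycarbonyl)-3-pentylphenoxy]-7-hydroxy-3,5-dioxododecanoate F1 as a mixture of diastereomers. Oxidation of the secondary alcohol of this β-hydroxy ketone with Dess–Martin periodinane (CH2Cl2, 0 °C) returns to the route at 11.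

Step 8. The chain may fold the wrong way: lactonisation through the C5 enol oxygen onto the benzyl ester, retro-Claisen cleavage of the 2-aryloxy-1,3-diketone, or stalling because the C6–C7 enolate masks the C7 carbonyl. The fallback keeps the C2-to-C7 aldol but locks the carboxyl in a dioxinone, so that neither lactonisation nor Claisen closure is possible. It sets out from 6.
- The lithium dienolate of commercial 2,2,6-trimethyl-4H-1,3-dioxin-4-one (LiN(SiMe3)2, THF, −78 °C, 2.2 equiv) is acylated by 6 to give tert-butyl 4-(benzyloxy)-2-[3-(2,2-dimethyl-4-oxo-4H-1,3-dioxin-6-yl)-2-oxopropoxy]-6-pentylbenzoate F2.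
- Its dianion (LiN(i-Pr)2, 2.2 equiv) is acylated at the aryloxy-bearing carbon by amide 10 to give tert-butyl 4-(benzyloxy)-2-{[1-(2,2-dimethyl-4-oxo-4H-1,3-dioxin-6-yl)-2,4-dioxononan-3-yl]oxy}-6-pentylbenzoate F3.
- Et3N in CH2Cl2, then dilute acid, lets the dioxinone C5 add to the pentyl ketone and aromatise, giving tert-butyl 4-(benzyloxy)-2-[(7-hydroxy-2,2-dimethyl-4-oxo-5-pentyl-4H-1,3-benzodioxin-6-yl)oxy]-6-pentylbenzoate F4.
- Opening of this isopropylidene-protected resorcylate with benzyl alcohol and Cs2CO3 (THF, 60 °C) releases acetone and returns to the route at 13.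

Step 1. Carboxylation may occur in part at the position between the two hydroxyls, conversion may be incomplete, and the acid may decarboxylate during acidic work-up or during the esterification that follows. The fallback brings in the carboxyl carbon as an aldehyde and sets out from 1.
- Vilsmeier–Haack formylation (POCl3, DMF, 0 °C → rt, aqueous hydrolysis) should give 2,4-dihydroxy-6-pentylbenzaldehyde F5.
- Benzylation of the non-chelated hydroxyl (BnBr, K2CO3, acetone) gives 4-(benzyloxy)-2-hydroxy-6-pentylbenzaldehyde F6.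
- Pinnick oxidation (NaClO2, NaH2PO4, 2-methyl-2-butene, t-BuOH/H2O) gives 4-(benzyloxy)-2-hydroxy-6-pentylbenzoic acid F7.
- Esterification with tert-butyl 2,2,2-trichloroacetimidate as in step 2 returns to the route at 4.

**Further compounds**
F1 | step 7 | benzyl 6-[5-(benzyloxy)-2-(tert-butoxycarbonyl)-3-pentylphenoxy]-7-hydroxy-3,5-dioxododecanoate (mixture of diastereomers) | CCCCCC(O)C(Oc1cc(OCc2ccccc2)cc(CCCCC)c1C(=O)OC(C)(C)C)C(=O)CC(=O)CC(=O)OCc1ccccc1
F2 | step 8 | tert-butyl 4-(benzyloxy)-2-[3-(2,2-dimethyl-4-oxo-4H-1,3-dioxin-6-yl)-2-oxopropoxy]-6-pentylbenzoate | CC1(C)OC(CC(=O)COc2cc(OCc3ccccc3)cc(CCCCC)c2C(=O)OC(C)(C)C)=CC(=O)O1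
F3 | step 8 | tert-butyl 4-(benzyloxy)-2-{[1-(2,2-dimethyl-4-oxo-4H-1,3-dioxin-6-yl)-2,4-dioxononan-3-yl]oxy}-6-pentylbenzoate (enolisable, no configuration assigned) | CC1(C)OC(CC(=O)C(Oc2cc(OCc3ccccc3)cc(CCCCC)c2C(=O)OC(C)(C)C)C(=O)CCCCC)=CC(=O)O1
F4 | step 8 | tert-butyl 4-(benzyloxy)-2-[(7-hydroxy-2,2-dimethyl-4-oxo-5-pentyl-4H-1,3-benzodioxin-6-yl)oxy]-6-pentylbenzoate | CCCCCc1c(Oc2cc(OCc3ccccc3)cc(CCCCC)c2C(=O)OC(C)(C)C)c(O)cc2OC(C)(C)OC(=O)c12
F5 | step 1 | 2,4-dihydroxy-6-pentylbenzaldehyde | CCCCCc1cc(O)cc(O)c1C=O
F6 | step 1 | 4-(benzyloxy)-2-hydroxy-6-pentylbenzaldehyde | CCCCCc1cc(OCc2ccccc2)cc(O)c1C=O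
F7 | step 1 | 4-(benzyloxy)-2-hydroxy-6-pentylbenzoic acid | CCCCCc1cc(OCc2ccccc2)cc(O)c1C(=O)O
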